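## The problem

The chain is numbered from the prenyl end: C3=C4 (dimethylvinyl alkene), C5H2, the C6 ketone, ring carbons C7 (quaternary), C8–C10 (CH2) and C11 (quaternary), C12H2, the C13 ketone, C14H2, C15(CH3)=C16H, and the benzylic C17H2 on the quinone.

Target 29 is a chain hung on two rings that share no atoms: a cis-1,2-dimethylcyclopentane in the middle and a 2-methyl-1,4-benzoquinone at the end. The task is therefore chain building at two neighbouring quaternary carbons, not ring annulation. The only stereocentres are C7 and C11, both quaternary, both R, with the methyl groups cis. No other stereocentre can relay to them, so their relative configuration is best fixed by a ring fusion and their absolute configuration by breaking the symmetry of a meso precursor; once set they cannot epimerise. C7 carries a one-carbon arm (C6) and C11 a two-carbon arm (C12–C13), which are exactly the two ends of a cleaved C6–C13 bond in a cis-fused five-membered ring. The C6 and C13 ketones are each β,γ-unsaturated and are 1,5-related, so acid or base invites alkene conjugation or intramolecular aldol closure. The quinone is an oxidant and Michael acceptor that tolerates no organometallic reagent, so ketones and quinone must appear last, from carbinols and a hydroquinone dimethyl ether. The E-trisubstituted alkene C15(CH3)=C16 with C17 on C16 is formally a methyl group and an arylmethyl group added syn across a terminal alkyne C15≡C16. The C13 oxygen sits homopropargylic to that alkyne, which lets one three-component operation join the aromatic and terpenoid halves.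

## Retrosynthesis

**Unmasking.** Target 29 is taken back without cutting any C–C bond to diketone 28 (quinone as dimethyl ether), then to diol 27, then to bis-silyl ether 26. The arene is oxidised last because the quinone would not survive carbinol deprotection or organometallic steps. The ketones are carried as silyl-protected carbinols because an organoaluminium reagent would add to them and because the 1,5-diketone should see as few reagents as possible. The forward steps must oxidise two carbinols under neutral conditions and oxidise the arene without touching two trisubstituted alkenes.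

**Key disconnection.** In 26 the C15–CH3 and C16–C17 bonds are cut together, giving terminal alkyne 18, trimethylaluminium 24 and benzylic chloride 23. The neighbouring cuts are weaker. An olefination across C15=C16 would have to set a trisubstituted geometry beside an enolisable C13 carbonyl. A cut at C13–C14 or C14–C15 with the alkene intact needs a geometrically pure trisubstituted allyl partner that would itself come from the same carbometalation. The chosen cut makes the E geometry a consequence of syn addition, splits off the whole aromatic half, and leaves 18 with no alkene geometry to control. The forward reaction must put methyl on the internal carbon, keep the alkenyl metal configurationally intact through a zerovalent-palladium coupling, and ignore the C3=C4 alkene and both silyl ethers.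

**Benzylic chloride.** Chloride 23 goes back through alcohol 22 and aldehyde 21 to salicylaldehyde 20, and by removal of the formyl carbon (C17) to phenol 19. Phenol 19 has a single free ortho position, so the formylation has no regiochemical choice; direct chloromethylation of a dimethoxytoluene would attack the wrong ring position.

**C13–C14.** Alkyne 18 is the bis-silyl ether of diol 17, and 17 is cut at C13–C14 into lactol 15 and propargyl bromide 16. The lactol is the hydroxy aldehyde in masked form: one ring holds the C6 hydroxyl and the C13 aldehyde, so no protecting group is needed between C6 and C13 chemistry. The forward reaction must add an allenyl metal to the open form of a lactol and give the homopropargylic, not the allenic, carbinol.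

**Prenyl arm.** Lactol 15 comes from lactone 14 by partial reduction. The C3=C4 alkene of 14 is cut by metathesis into allyl lactone 12 and 2-methyl-2-butene 13, and 12 is cut at C5–C6 into aldehyde acid 9 and allyl bromide 10. Direct prenyl transfer to the aldehyde was set aside because prenyl metals normally attack through their tertiary terminus. Allylation followed by cross-metathesis costs one more step but has no regiochemical question, and the metathesis is placed before any alkyne is present.

**Ring cleavage and desymmetrisation.** Aldehyde acid 9 is reconnected between C6 and C13 to silyl enol ether 8, the ozonolysis substrate. One cleavage gives both arms at the right length and oxidation level, an aldehyde on C7 and an acetic acid on C11. Enol ether 8 comes from meso ketone 7 by enantioselective deprotonation, the only step that sets absolute configuration. The forward step must distinguish the two enantiotopic α-methylene groups of 7.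

**Bicyclic core.** Ketone 7 comes from monoketal 5 by deoxygenation of the free carbonyl and ketal hydrolysis, and 5 from meso dione 4. Dione 4 comes from tetraester 3, which is cut at four C–C bonds into 2,3-butanedione 1 and two molecules of dimethyl 3-oxoglutarate 2. The cis ring fusion of the bicyclo[3.3.0]octane fixes the cis relation of the two methyl-bearing quaternary carbons from achiral, cheap materials.

## Roads not taken

**Alternative 1:** The cyclopentane is traced to a cyclohexene made by Diels–Alder addition of buta-1,3-diene A1 to 2,3-dimethylmaleic anhydride A2, giving the meso cis-anhydride A3 and forming C7–C8 and C10–C11. Its merits are real. Both quaternary carbons and their cis relation come from one cycloaddition of commodity chemicals. A3 is also an ideal substrate for catalytic enantioselective anhydride alcoholysis, which is arguably a more dependable and more economical source of absolute configuration than the stoichiometric chiral amide used here. The weak points lie after the key step. A2 is a tetrasubstituted, sluggish dienophile that needs forcing conditions. The six-membered ring must be cut, reclosed and stripped of a carbon and an oxygen, four or five steps that form no bond of the target. Both ring substituents emerge as carboxyl carbons directly on the ring, so C12 is missing and must be added by a one-carbon homologation. The chosen plan sets against the better enantiocontrol a ring cleavage (8 to 9) that delivers C6 and C12–C13 at the correct length and oxidation level in one step. The alkyne chemistry downstream would be the same, so this road is simply longer.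

**Alternative 2:** The C7–C11 bond is cut, leading to the nine-membered lactone A4. Its silyl ketene acetal would rearrange through a ring-enforced boat transition state (Ireland–Claisen ring contraction) to acid A5, with carboxyl and propenyl cis. This road forms the most hindered bond of the molecule directly. Absolute configuration would come by chirality transfer from one secondary carbinol centre in A4, which is easy to obtain enantiopure and likely to give higher enantiomeric purity than a chiral-base deprotonation. Against this, A4 needs a medium-ring lactonisation and a Z-trisubstituted ring alkene, and the rearrangement must create two quaternary centres from a fully substituted ketene acetal. The propenyl group of A5 also carries no oxygen: C13 would have to be oxidised regioselectively, and C14 then joined to C15 through ketone enolate chemistry. That is a weaker way to set the C15=C16 geometry than methylalumination. Cleaving the propenyl group to an aldehyde instead loses C13 and C14. The chosen plan gives up the better stereochemical pedigree for a core made in fewer operations and an arm on C11 that already ends in the C13 carbonyl.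

**Alternative 3:** The C6–C7 and C11–C12 bonds are cut together. Irradiation of the appropriate enantiomer of the chiral dioxinone A6 with 1,2-dimethylcyclopentene A7 would give the cis-anti-cis photoadduct A8, and retro-aldol opening would give keto acid A9. This is the shortest way to the core. One step makes both quaternary centres and both ring-to-chain bonds, the alkene partner is symmetrical so no regiochemistry arises, and A9 has C6 and C13 differentiated at the right oxidation levels. It could reach the stage of compound 9 in about three steps against six, a clear advantage in step count. The weak points are the [2+2] addition to a tetrasubstituted alkene beside a crowded dioxinone, the often modest facial control from the acetal centre of A6, and the need for a photochemical step at scale with a volatile alkene in excess. In addition, C6 arrives in A9 as an acetyl group. The dimethylvinyl unit would have to be attached at C5 by enolate alkenylation or by aldol and dehydration, and the latter tends to give the conjugated isomer. The chosen plan answers with thermal, scalable reactions on a ring system where each is known, and with an aldehyde at C6 that takes the C5–C3 unit without enolate chemistry next to a quaternary carbon.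

Key step: step 16

Assumption: the lithium amide enantiomer is taken to be the one that removes the proton leading to enol ether 8.
Assumption: the carbinol centres at C6 and C13 (and the lactol carbon of 15) are carried as epimer mixtures, since step 18 converts both carbinols into ketones.

## Route

Step 1
Reactants: 1 2,3-butanedione; 2 dimethyl 3-oxoglutarate (2 equiv)
Product: 3 tetramethyl cis-3,7-dihydroxy-1,5-dimethylbicyclo[3.3.0]octa-2,6-diene-2,4,6,8-tetracarboxylate
Conditions: aq. NaHCO3, rt, 24 h
Reagents that add atoms: none
Why: Weiss–Cook condensation: two aldol/Michael sequences between the 1,2-diketone and two oxoglutarate molecules close both five-membered rings, and the 1,5-fusion of two cyclopentanes can only be cis, which fixes the relative configuration of the future C7 and C11.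

Step 2
Reactants: 3 tetraester
Product: 4 cis-1,5-dimethylbicyclo[3.3.0]octane-3,7-dione (meso)
Conditions: 1 M HCl, AcOH, reflux
Reagents that add atoms: none
Why: Acid hydrolysis of the four β-keto esters and fourfold decarboxylation; the quaternary bridgeheads are untouched, so the cis fusion is kept.

Step 3
Reactants: 4 meso dione
Product: 5 cis-1,5-dimethylbicyclo[3.3.0]octane-3,7-dione mono(2,2-dimethylpropane-1,3-diyl) ketal (achiral)
Conditions: 2,2-dimethylpropane-1,3-diol (1 equiv), p-TsOH (cat.), toluene, reflux, Dean–Stark
Reagents that add atoms: 2,2-dimethylpropane-1,3-diol, OCC(C)(C)CO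
Why: Acid-catalysed ketalisation with one equivalent of diol should favour the monoketal of this symmetrical dione; unreacted dione and bisketal are separable and can be re-equilibrated.

Step 4
Reactants: 5 monoketal
Product: 7 cis-1,5-dimethylbicyclo[3.3.0]octan-3-one (meso), via deoxygenated ketal 6 (not isolated)
Conditions: N2H4·H2O, KOH, diethylene glycol, 130 → 200 °C; then 2 M HCl, THF, rt
Reagents that add atoms: water, O
Why: Wolff–Kishner reduction (Huang-Minlon modification) removes the free carbonyl while the base-stable ketal survives; aqueous acid then hydrolyses the crude ketal to the ketone, which keeps a mirror plane through C3 and C7 of the bicycle.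

Step 5
Reactants: 7 meso ketone
Product: 8 (1S,5R)-1,5-dimethyl-3-(trimethylsilyloxy)bicyclo[3.3.0]oct-2-ene
Conditions: lithium bis(1-phenylethyl)amide (from the C2-symmetric amine and n-BuLi, with the enantiomer chosen for 8), LiCl, THF, −100 °C; TMSCl, −100 → −78 °C
Reagents that add atoms: chlorotrimethylsilane, C[Si](C)(C)Cl
Why: Enantioselective deprotonation of a meso ketone by a homochiral lithium amide, a known desymmetrisation of cis-fused bicyclo[3.3.0]octan-3-ones; the amide distinguishes the two enantiotopic α-methylene groups and silylation fixes the choice, which is what makes C7 and C11 non-equivalent and sets the absolute configuration of both.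

Step 6
Reactants: 8 silyl enol ether
Product: 9 2-[(1R,2R)-2-formyl-1,2-dimethylcyclopentyl]acetic acid
Conditions: O3, CH2Cl2/MeOH, −78 °C; Me2S, −78 °C → rt; aqueous work-up
Reagents that add atoms: ozone, [O-][O+]=O
Why: Ozonolysis of a silyl enol ether with reductive work-up cleaves the electron-rich C=C to an aldehyde at the former CH carbon (C6) and, after loss of the silyl group, a carboxylic acid at the former silyloxy carbon (C13); the aldehyde sits on a quaternary carbon and cannot epimerise.

Step 7
Reactants: 9 aldehyde acid; 10 allyl bromide
Product: 12 (1R,6R)-2-allyl-1,6-dimethyl-3-oxabicyclo[4.3.0]nonan-4-one (C2 epimers), via hydroxy acid 11 (not isolated)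
Conditions: In powder, THF/H2O (1:1), rt; then p-TsOH (cat.), toluene, 60 °C
Reagents that add atoms: none
Why: Barbier allylation: allylindium formed in the flask adds to the aldehyde in water in the presence of the free acid (the open form is in equilibrium with any cyclic pseudo-acid), forming C5–C6; acid then closes the cis-fused δ-lactone, favoured by the two quaternary carbons, and the C6 carbinol epimers are inconsequential.

Step 8
Reactants: 12 allyl lactone; 13 2-methyl-2-butene (excess)
Product: 14 (1R,6R)-1,6-dimethyl-2-(3-methylbut-2-en-1-yl)-3-oxabicyclo[4.3.0]nonan-4-one (C2 epimers)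
Conditions: second-generation Grubbs catalyst (H2IMes)(PCy3)Cl2Ru=CHPh (5 mol %), 2-methyl-2-butene/CH2Cl2, 40 °C
Reagents that add atoms: none
Why: Olefin cross-metathesis of a terminal alkene with excess 2-methyl-2-butene exchanges the methylene terminus for an isopropylidene group with loss of propene, a known way to turn allyl into prenyl; it is run before any alkyne is present because alkynes interfere with ruthenium carbenes.

Step 9
Reactants: 14 prenyl lactone
Product: 15 (1R,6R)-1,6-dimethyl-2-(3-methylbut-2-en-1-yl)-3-oxabicyclo[4.3.0]nonan-4-ol (lactol, epimer mixture)
Conditions: i-Bu2AlH (1.1 equiv), CH2Cl2, −78 °C; aq. potassium sodium tartrate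
Reagents that add atoms: none
Why: Partial reduction of a lactone: the aluminium hemiacetal is stable at −78 °C and gives the lactol on work-up, which masks the C13 aldehyde and the C6 hydroxyl in one ring.

Step 10
Reactants: 15 lactol; 16 propargyl bromide (excess)
Product: 17 1-[(1R,2R)-2-(2-hydroxypent-4-yn-1-yl)-1,2-dimethylcyclopentyl]-4-methylpent-3-en-1-ol (carbinol epimers)
Conditions: activated Zn dust, THF/sat. aq. NH4Cl, 0 °C → rt
Reagents that add atoms: none
Why: Barbier propargylation: the allenylzinc species formed from propargyl bromide and zinc adds through a cyclic SE2′ transition state to the aldehyde tautomer of the lactol, forming C13–C14 and giving the homopropargylic carbinol; the C13 epimers are inconsequential.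

Step 11
Reactants: 17 diol
Product: 18 bis(tert-butyldimethylsilyl) ether of 17 (silyloxy groups at C6 and C13, terminal alkyne C15≡C16)
Conditions: TBSOTf (3 equiv), 2,6-lutidine, CH2Cl2, −78 → 0 °C
Reagents that add atoms: tert-butyldimethylsilyl trifluoromethanesulfonate, CC(C)(C)[Si](C)(C)OS(=O)(=O)C(F)(F)F
Why: Silylation with the silyl triflate is needed because the C6 carbinol is flanked by a quaternary carbon; the alkyne C–H and the trisubstituted alkene are inert to the buffered triflate at low temperature.

Step 12
Reactants: 19 4-methoxy-2-methylphenol
Product: 20 2-hydroxy-5-methoxy-3-methylbenzaldehyde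
Conditions: (CH2O)n, MgCl2, Et3N, MeCN, reflux; aq. HCl
Reagents that add atoms: formaldehyde (as paraformaldehyde), C=O
Why: Magnesium-mediated ortho-formylation of a phenol (Casnati–Skattebøl): the magnesium phenoxide delivers formaldehyde to the only free ortho position and hydride transfer to a second formaldehyde gives the aldehyde, which installs C17.

Step 13
Reactants: 20 salicylaldehyde
Product: 21 2,5-dimethoxy-3-methylbenzaldehyde
Conditions: MeI, K2CO3, DMF, rt
Reagents that add atoms: iodomethane, CI
Why: Williamson etherification of the phenoxide; the aldehyde is inert to these conditions.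

Step 14
Reactants: 21 aldehyde
Product: 22 (2,5-dimethoxy-3-methylphenyl)methanol
Conditions: NaBH4, MeOH, 0 °C
Reagents that add atoms: none
Why: Borohydride reduction of an aryl aldehyde to the benzylic alcohol.

Step 15
Reactants: 22 benzylic alcohol
Product: 23 1-(chloromethyl)-2,5-dimethoxy-3-methylbenzene
Conditions: SOCl2, CH2Cl2, 0 °C → rt
Reagents that add atoms: thionyl chloride, O=S(Cl)Cl
Why: Chlorination through the chlorosulfite, fast for an electron-rich benzylic alcohol; the chloride is used soon after preparation because it is a reactive alkylating agent.

Step 16
Reactants: 18 bis-silyl ether alkyne; 24 trimethylaluminium; 23 benzylic chloride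
Product: 26 bis(tert-butyldimethylsilyl) ether of the complete skeleton with the (15E)-alkene and the 2,5-dimethoxy-3-methylbenzyl group on C16 (C6/C13 epimers), via alkenylalane 25 (not isolated)
Conditions: AlMe3 (2.5 equiv), Cp2ZrCl2 (0.25 equiv), ClCH2CH2Cl, 0 °C → rt; volatiles removed in vacuo; 23, Pd(PPh3)4 (5 mol %), THF, rt
Reagents that add atoms: none
Why: Zirconium-catalysed methylalumination of a terminal alkyne followed by palladium-catalysed coupling of the alkenylalane with a benzylic chloride (Negishi carboalumination and cross-coupling), a known pairing for prenylated arenes. AlMe3 and Cp2ZrCl2 form a methylzirconium–aluminium species that adds methyl to the internal carbon C15 and the metal to the terminal carbon C16 in a syn fashion, and transmetalation leaves the (E)-alkenyldimethylalane 25 with CH3 and aluminium cis. Zerovalent palladium from Pd(PPh3)4 inserts into the C–Cl bond of 23, the alkenyl group passes from aluminium to palladium with retention, and reductive elimination forms C16–C17 without change of alkene geometry. No ring closes and no stereocentre is formed; the step forms C15–CH3 and C16–C17 and joins the two halves. It needs regioselectivity (methyl on C15), syn addition (E alkene) and chemoselectivity for the alkyne, and these are secured by the terminal alkyne, by the inertness of the trisubstituted C3=C4 alkene to methylzirconation, and by having both carbonyls masked as silyl ethers. Alkenyl transfers from aluminium faster than methyl, and stripping excess AlMe3 before the coupling suppresses methyl–benzyl coupling. Keeping the carbometalation at or below room temperature avoids the chelation-driven loss of geometry known for homopropargylic oxygen donors.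

Step 17
Reactants: 26 bis-silyl ether
Product: 27 1-[(1R,2R)-2-[(4E)-6-(2,5-dimethoxy-3-methylphenyl)-2-hydroxy-4-methylhex-4-en-1-yl]-1,2-dimethylcyclopentyl]-4-methylpent-3-en-1-ol (carbinol epimers)
Conditions: Bu4NF, THF, rt → 50 °C
Reagents that add atoms: none
Why: Fluoride-induced desilylation; warming is allowed for the hindered C6 silyl ether, and the diol has no base-sensitive group at this stage.

Step 18
Reactants: 27 diol
Product: 28 1-[(1R,2R)-2-[(4E)-6-(2,5-dimethoxy-3-methylphenyl)-4-methyl-2-oxohex-4-en-1-yl]-1,2-dimethylcyclopentyl]-4-methylpent-3-en-1-one
Conditions: Dess–Martin periodinane (3 equiv), NaHCO3, CH2Cl2, 0 °C → rt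
Reagents that add atoms: none
Why: Dess–Martin oxidation converts both secondary carbinols into ketones under buffered, near-neutral conditions, so the β,γ-alkenes should stay out of conjugation and the 1,5-diketone should not undergo aldol closure; the C6/C13 epimer mixtures converge to one compound.

Step 19
Reactants: 28 diketone
Product: 29 2-methyl-6-[(2E)-3-methyl-6-[(1R,2R)-1,2-dimethyl-2-(4-methylpent-3-enoyl)cyclopentyl]-5-oxohex-2-en-1-yl]-1,4-benzoquinone (target)
Conditions: (NH4)2Ce(NO3)6 (2.5 equiv), MeCN/H2O, 0 °C, short reaction time
Reagents that add atoms: water, O
Why: Oxidative demethylation of a 1,4-dimethoxyarene by tetravalent cerium: two one-electron oxidations with water addition release two methanol molecules and give the para-quinone, a reaction routinely run in the presence of prenyl-type alkenes.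

## Compound list

1 | 2,3-butanedione | CC(=O)C(C)=O | starting material
2 | dimethyl 3-oxoglutarate | COC(=O)CC(=O)CC(=O)OC | starting material
3 | tetramethyl cis-3,7-dihydroxy-1,5-dimethylbicyclo[3.3.0]octa-2,6-diene-2,4,6,8-tetracarboxylate | COC(=O)C1C(O)=C(C(=O)OC)[C@]2(C)C(C(=O)OC)C(O)=C(C(=O)OC)[C@]12C | intermediate
4 | cis-1,5-dimethylbicyclo[3.3.0]octane-3,7-dione (meso) | O=C1C[C@]2(C)CC(=O)C[C@]2(C)C1 | intermediate
5 | cis-1,5-dimethylbicyclo[3.3.0]octane-3,7-dione mono(2,2-dimethylpropane-1,3-diyl) ketal | O=C1C[C@]2(C)CC3(C[C@]2(C)C1)OCC(C)(C)CO3 | intermediate
6 | cis-1,5-dimethylbicyclo[3.3.0]octan-3-one 2,2-dimethylpropane-1,3-diyl ketal | C1C[C@]2(C)CC3(C[C@]2(C)C1)OCC(C)(C)CO3 | intermediate (not isolated)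
7 | cis-1,5-dimethylbicyclo[3.3.0]octan-3-one (meso) | O=C1C[C@]2(C)CCC[C@]2(C)C1 | intermediate
8 | (1S,5R)-1,5-dimethyl-3-(trimethylsilyloxy)bicyclo[3.3.0]oct-2-ene | C[Si](C)(C)OC1=C[C@]2(C)CCC[C@]2(C)C1 | intermediate
9 | 2-[(1R,2R)-2-formyl-1,2-dimethylcyclopentyl]acetic acid | O=C[C@]1(C)CCC[C@]1(C)CC(=O)O | intermediate
10 | allyl bromide | C=CCBr | starting material
11 | 2-[(1R,2R)-2-(1-hydroxybut-3-en-1-yl)-1,2-dimethylcyclopentyl]acetic acid (carbinol epimers) | C=CCC(O)[C@]1(C)CCC[C@]1(C)CC(=O)O | intermediate (not isolated)
12 | (1R,6R)-2-allyl-1,6-dimethyl-3-oxabicyclo[4.3.0]nonan-4-one (C2 epimers) | C=CCC1OC(=O)C[C@@]2(C)CCC[C@@]12C | intermediate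
13 | 2-methyl-2-butene | CC=C(C)C | starting material
14 | (1R,6R)-1,6-dimethyl-2-(3-methylbut-2-en-1-yl)-3-oxabicyclo[4.3.0]nonan-4-one (C2 epimers) | CC(C)=CCC1OC(=O)C[C@@]2(C)CCC[C@@]12C | intermediate
15 | (1R,6R)-1,6-dimethyl-2-(3-methylbut-2-en-1-yl)-3-oxabicyclo[4.3.0]nonan-4-ol (epimer mixture) | CC(C)=CCC1OC(O)C[C@@]2(C)CCC[C@@]12C | intermediate
16 | propargyl bromide | C#CCBr | starting material
17 | 1-[(1R,2R)-2-(2-hydroxypent-4-yn-1-yl)-1,2-dimethylcyclopentyl]-4-methylpent-3-en-1-ol (carbinol epimers) | CC(C)=CCC(O)[C@]1(C)CCC[C@]1(C)CC(O)CC#C | intermediate
18 | bis(tert-butyldimethylsilyl) ether of 17 | CC(C)=CCC(O[Si](C)(C)C(C)(C)C)[C@]1(C)CCC[C@]1(C)CC(O[Si](C)(C)C(C)(C)C)CC#C | intermediate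
19 | 4-methoxy-2-methylphenol | Cc1cc(OC)ccc1O | starting material
20 | 2-hydroxy-5-methoxy-3-methylbenzaldehyde | Cc1cc(OC)cc(C=O)c1O | intermediate
21 | 2,5-dimethoxy-3-methylbenzaldehyde | Cc1cc(OC)cc(C=O)c1OC | intermediate
22 | (2,5-dimethoxy-3-methylphenyl)methanol | Cc1cc(OC)cc(CO)c1OC | intermediate
23 | 1-(chloromethyl)-2,5-dimethoxy-3-methylbenzene | COc1cc(C)c(OC)c(CCl)c1 | intermediate
24 | trimethylaluminium | C[Al](C)C | starting material
25 | (E)-alkenyldimethylalane from 18 (CH3 on C15, AlMe2 on C16, cis to each other) | CC(C)=CCC(O[Si](C)(C)C(C)(C)C)[C@]1(C)CCC[C@]1(C)CC(O[Si](C)(C)C(C)(C)C)C/C(C)=C/[Al](C)C | intermediate (not isolated)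
26 | bis(tert-butyldimethylsilyl) ether of 27 | CC(C)=CCC(O[Si](C)(C)C(C)(C)C)[C@]1(C)CCC[C@]1(C)CC(O[Si](C)(C)C(C)(C)C)C/C(C)=C/Cc1cc(OC)cc(C)c1OC | intermediate
27 | 1-[(1R,2R)-2-[(4E)-6-(2,5-dimethoxy-3-methylphenyl)-2-hydroxy-4-methylhex-4-en-1-yl]-1,2-dimethylcyclopentyl]-4-methylpent-3-en-1-ol (carbinol epimers) | CC(C)=CCC(O)[C@]1(C)CCC[C@]1(C)CC(O)C/C(C)=C/Cc1cc(OC)cc(C)c1OC | intermediate
28 | 1-[(1R,2R)-2-[(4E)-6-(2,5-dimethoxy-3-methylphenyl)-4-methyl-2-oxohex-4-en-1-yl]-1,2-dimethylcyclopentyl]-4-methylpent-3-en-1-one | CC(C)=CCC(=O)[C@]1(C)CCC[C@]1(C)CC(=O)C/C(C)=C/Cc1cc(OC)cc(C)c1OC | intermediate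
29 | 2-methyl-6-[(2E)-3-methyl-6-[(1R,2R)-1,2-dimethyl-2-(4-methylpent-3-enoyl)cyclopentyl]-5-oxohex-2-en-1-yl]-1,4-benzoquinone | CC(C)=CCC(=O)[C@]1(C)CCC[C@]1(C)CC(=O)C/C(C)=C/CC1=CC(=O)C=C(C)C1=O | target

## Step count and risks

Total: 19 steps. Longest linear sequence: 15 steps (steps 1–11 and 16–19); the benzylic chloride branch is 4 steps (steps 12–15).

**Step 16 (key step).** The methylalumination may be slow or incompletely regioselective on an alkyne two atoms from a silyloxy-bearing carbon and near a crowded ring. Methyl rather than alkenyl may transfer from aluminium to the benzylpalladium intermediate. The electron-rich benzylic chloride may homocouple or self-alkylate under Lewis-acidic conditions, and a silyl ether may be lost to the aluminium Lewis acid. Fallback, from 18 back to 26: the two bond formations are separated and the polarity of the coupling reversed. The same methylalumination of 18 is quenched with I2 to give the (E)-alkenyl iodide F1. Chloride 23 is converted with Zn dust and LiCl in THF into the benzylic zinc chloride F2. Negishi coupling of F1 with F2 under Pd(PPh3)4 in THF forms C16–C17 and rejoins the route at 26.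

**Step 5.** Discrimination between the enantiotopic α-methylene groups may be incomplete, leaving material that is not a single enantiomer, and no later step raises enantiomeric purity by itself. The sense of induction also has to be established. Fallback, from 7 back to 9: deprotonation with achiral LiN(i-Pr)2 and TMSCl gives 8 together with its enantiomer F3. Ozonolysis as in step 6 gives 9 together with its enantiomer F4. Crystallisation with 1-phenylethylamine (whichever enantiomer gives the less soluble salt with 9) gives the ammonium salt F5, and acidification releases 9. The same salt formation can be used to upgrade 9 from the main route.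

**Step 10.** The ring-chain equilibrium of lactol 15 may lie so far on the closed side (two quaternary carbons in the ring) that addition is slow and protonation of the allenylzinc reagent wins; some allenic carbinol may also form. Fallback, from 14 back to 18: the lactone is opened with Me(MeO)NH·HCl and AlMe3 to the hydroxy Weinreb amide F6, which is silylated at once with TBSOTf to the silyl ether amide F7. Reduction with i-Bu2AlH gives the open-chain aldehyde F8, which cannot close to a lactol. Zinc-mediated propargylation gives the mono-silylated homopropargylic alcohol F9, and silylation with TBSOTf gives 18.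

**Step 7.** The aldehyde is neopentylic and may be held as a cyclic pseudo-acid, so that allyl transfer stalls. Fallback, from 9 back to 12: esterification with TMSCHN2 gives the aldehyde methyl ester F10, which has no cyclic form. Hosomi–Sakurai allylation (allyltrimethylsilane, TiCl4, CH2Cl2, −78 °C) gives the hydroxy ester F11, and acid-catalysed lactonisation gives 12.

**Step 19.** The acid released during the cerium oxidation may move the β,γ-alkenes into conjugation or trigger aldol closure of the 1,5-diketone. Fallback, from 27 to 29: the order of the last two oxidations is reversed. (NH4)2Ce(NO3)6 is applied to diol 27, which has no ketone, to give the quinone diol F12. Buffered Dess–Martin oxidation, worked up by filtration through silica without a reducing wash, then gives 29.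

## Further compounds

F1 | step 16 | (E)-alkenyl iodide from 18 (CH3 on C15, iodine on C16) | CC(C)=CCC(O[Si](C)(C)C(C)(C)C)[C@]1(C)CCC[C@]1(C)CC(O[Si](C)(C)C(C)(C)C)C/C(C)=C/I
F2 | step 16 | (2,5-dimethoxy-3-methylbenzyl)zinc chloride | COc1cc(C)c(OC)c(C[Zn]Cl)c1
F3 | step 5 | (1R,5S)-1,5-dimethyl-3-(trimethylsilyloxy)bicyclo[3.3.0]oct-2-ene (enantiomer of 8) | C[Si](C)(C)OC1=C[C@@]2(C)CCC[C@@]2(C)C1
F4 | step 5 | 2-[(1S,2S)-2-formyl-1,2-dimethylcyclopentyl]acetic acid (enantiomer of 9) | O=C[C@@]1(C)CCC[C@@]1(C)CC(=O)O
F5 | step 5 | 1-phenylethylammonium salt of 9 (one amine enantiomer, its stereocentre left unspecified in the SMILES) | O=C[C@]1(C)CCC[C@]1(C)CC(=O)[O-].CC([NH3+])c1ccccc1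
F6 | step 10 | 2-[(1R,2R)-2-(1-hydroxy-4-methylpent-3-en-1-yl)-1,2-dimethylcyclopentyl]-N-methoxy-N-methylacetamide | CC(C)=CCC(O)[C@]1(C)CCC[C@]1(C)CC(=O)N(C)OC
F7 | step 10 | tert-butyldimethylsilyl ether of F6 | CC(C)=CCC(O[Si](C)(C)C(C)(C)C)[C@]1(C)CCC[C@]1(C)CC(=O)N(C)OC
F8 | step 10 | 2-[(1R,2R)-2-(1-(tert-butyldimethylsilyloxy)-4-methylpent-3-en-1-yl)-1,2-dimethylcyclopentyl]acetaldehyde | CC(C)=CCC(O[Si](C)(C)C(C)(C)C)[C@]1(C)CCC[C@]1(C)CC=O
F9 | step 10 | C6 mono(tert-butyldimethylsilyl) ether of 17 | CC(C)=CCC(O[Si](C)(C)C(C)(C)C)[C@]1(C)CCC[C@]1(C)CC(O)CC#C
F10 | step 7 | methyl 2-[(1R,2R)-2-formyl-1,2-dimethylcyclopentyl]acetate | O=C[C@]1(C)CCC[C@]1(C)CC(=O)OC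
F11 | step 7 | methyl 2-[(1R,2R)-2-(1-hydroxybut-3-en-1-yl)-1,2-dimethylcyclopentyl]acetate | C=CCC(O)[C@]1(C)CCC[C@]1(C)CC(=O)OC
F12 | step 19 | quinone diol: 29 with both ketones as carbinols | CC(C)=CCC(O)[C@]1(C)CCC[C@]1(C)CC(O)C/C(C)=C/CC1=CC(=O)C=C(C)C1=O
A1 | alternative 1 | buta-1,3-diene | C=CC=C
A2 | alternative 1 | 2,3-dimethylmaleic anhydride | CC1=C(C)C(=O)OC1=O
A3 | alternative 1 | meso cis-1,2-dimethylcyclohex-4-ene-1,2-dicarboxylic anhydride | C[C@]12CC=CC[C@@]1(C)C(=O)OC2=O
A4 | alternative 2 | (7Z,9R)-3,7,9-trimethyloxacyclonon-7-en-2-one (C3 epimers) | C[C@H]1OC(=O)C(C)CCC/C(C)=C\1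
A5 | alternative 2 | (1R,2R)-1,2-dimethyl-2-[(E)-prop-1-enyl]cyclopentane-1-carboxylic acid (carboxyl and propenyl cis) | OC(=O)[C@]1(C)CCC[C@]1(C)/C=C/C
A6 | alternative 3 | 2-tert-butyl-6-methyl-1,3-dioxin-4-one (one enantiomer; acetal centre left unspecified here and in A8) | CC1=CC(=O)OC(C(C)(C)C)O1
A7 | alternative 3 | 1,2-dimethylcyclopentene | CC1=C(C)CCC1
A8 | alternative 3 | cis-anti-cis tricyclic photoadduct (dioxanone, cyclobutane and cyclopentane rings) | C[C@@]12OC(C(C)(C)C)OC(=O)[C@@H]1[C@@]1(C)CCC[C@@]21C
A9 | alternative 3 | 2-[(1R,2R)-2-acetyl-1,2-dimethylcyclopentyl]acetic acid | CC(=O)[C@]1(C)CCC[C@]1(C)CC(=O)O
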